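3 questions stand open on 2 flasks: which ends higher, and the target in each.

| flask | starting material | gas | remark | time |
|---|---|---|---|---|
| theta | 0.69 M (in portions, 4) | 89 mM (held) | run made earlier; portions every 15 min |  |
| delta | 1.2 M (in portions, 4) | 89 mM (held) | run made earlier; portions every 15 min |  |
| Saturday's | 0.80 M (in portions, 4) | 89 mM (held) | the portions of starting material follow each other after 15 min, the first at the start | 10 h |
| Thursday's | 0.50 M | 89 mM | everything together at the start | 10 h |

| run | time / h | target / % | starting material / % |
|---|---|---|---|
| theta | 0.667 | 42.9 | 24.4 |
| theta | 1.33 | 81.1 | 6.9 |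
| theta | 2.00 | 87.4 | 1.0 |
| theta | 3.00 | 89.2 | 0.5 |
| theta | 4.00 | 90.6 | 0 |
| theta | 5.00 | 91.8 | 0 |
| delta | 0.667 | 43.4 | 24.3 |
| delta | 1.33 | 80.5 | 7.0 |
| delta | 2.00 | 87.0 | 0.1 |
| delta | 3.00 | 89.2 | 0 |
| delta | 4.00 | 91.0 | 0.3 |
| delta | 5.00 | 92.5 | 0 |

(scatter of a reading: 0.3 percentage points)

* which of the two ends with the higher amount of target, in percent of the starting material charged ("neither" if they lie within 2 percentage points) (Saturday's / Thursday's / neither)
* target at the end, in percent of the starting material charged, Saturday's
* target at the end, in percent of the starting material charged, Thursday's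

1. Count what is left, not what is made. From 3.00 h on, starting material reads 0.5 % or less in both runs, near the scatter of 0.3 percentage points. The charge not yet target is then the unfinished share. It reads 10.8 % at 3.00 h in the theta run and 10.8 % in the delta run.

2. First way, theta run: the share falls to 8.20 % by 5.00 h. That is 0.138 /h, and it leaves a target of 95.9 % at 10 h.

3. Second way, delta run: the share falls to 7.50 %. That is 0.182 /h, and it leaves 97.0 %.

4. The two ways part, and the last readings are what cheat. Those readings differ by 0.7 points, while two readings with this scatter typically differ by about 0.42 points. Each run's constant leans on one such reading, so the mean share, 7.85 %, serves better. It gives the clearing constant, the logarithmic fall of the unfinished share per hour: 0.160 /h, a half-life of 4.35 h.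

5. My reckoning for Saturday's is 96.5 %. Its portions wait 0.375 h on average, and that wait is worth 0.21 points to Thursday's, which reaches 96.7 %; the margin of 2 points is larger. Thursday's charge of 0.50 M lies below both runs, which is taken on trust.

The forecast: neither; Saturday's 96.4 % (94.5 % to 97.8 %), Thursday's 96.6 % (94.6 % to 98 %). “The main uncertainty is whether part of the gap is a permanent by-product.”

The flasks give neither: Saturday's 95.8 %, Thursday's 96.0 %.

    intermediate B → target (k = 2.71 /h)
    starting material → intermediate A (k = 0.461 /h)
    gas ⇌ reagent, rate k3*(csat - [reagent]) (kL = 4.45 /h)
    intermediate A ⇌ intermediate B (K = 0.570, k = 0.188 /h)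
    intermediate B → side product (k = 0.279 /h)
    starting material → target (k = 2.75 /h)

In Saturday's flask intermediate A crosses to intermediate B with a forward half-life of 3.7 h, the way back not counted, longer than the 0.26 h of intermediate B going to target. At 10.0 h intermediate A, the resting state, stands at 2.98 % against 0.178 % of intermediate B. The clearing constant takes Saturday's unfinished share at 5.00 h to 3.60 % at 10 h; Saturday's flask has 4.20 % not yet target, side product 1.05 % among it. Run back from the mean share to 2.5 h, the constant gives a target of 88.3 %, and Thursday's flask read then holds 89.1 %.

The readings stem from a simulated flask from invented constants.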